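**Retrosynthetic overview**
- The target comes from a one-pot acetal hydrolysis/desilylation of a protected ten-membered germacranolide; the carbocycle (ring B) is closed last by ring-closing metathesis at C4=C5.
- The metathesis precursor comes from a Nozaki–Hiyama–Kishi coupling at C9–C10 between fragment A (lactone aldehyde, C5–C9 and C11–C13, with the 2-methylbutanoate already on O8) and fragment B (a (Z)-vinyl iodide, C10, C14, C1–C4, C15).
- Fragment A comes from a chromium Barbier allylation of an (R)-3-(bromomethyl)-5-propenylbutenolide with silyloxyacetaldehyde (sets C7 and C8 from C6), then acylation and unmasking of C9.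
- The butenolide (ring A) comes from ester ring-closing metathesis of a kinetically resolved dienol; fragment B comes from propargyl alcohol by carbomagnesiation, cross-metathesis, α-iodination and acetalisation.
- Ring order: γ-lactone (ring A) first, ten-membered carbocycle (ring B) last.

Assumption: positions use germacrane numbering (ring C1–C10, lactone C11–C13 with C12 the carbonyl, C14 the aldehyde carbon, C15 the hydroxymethyl carbon); both Grignard reagents are bought as THF solutions.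

**Route**

Step 1
Reactants: 1 (2E)-but-2-enal; 2 vinylmagnesium bromide
Product: 3 (±)-(4E)-hexa-1,4-dien-3-ol
Conditions: THF, −78 to 0 °C; then H2O
Reagents that add atoms: none
Why: Grignard 1,2-addition to the enal gives the bis-allylic alcohol whose carbinol carbon becomes C6 (racemic at this stage).

Step 2
Reactants: 3 (±)-(4E)-hexa-1,4-dien-3-ol
Product: 4 (3S,4E)-hexa-1,4-dien-3-ol
Conditions: Ti(OiPr)4 (10 mol%), D-(−)-diisopropyl tartrate (15 mol%), t-BuOOH (0.6 equiv), 4 Å MS, CH2Cl2, −20 °C, to about 55% conversion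
Reagents that add atoms: none
Why: Sharpless kinetic resolution: with the D-tartrate the (3R)-alcohol is epoxidised quickly at its disubstituted propenyl bond, so the (3S)-alcohol (future 6R centre) is recovered in high ee.

Step 3
Reactants: 4 (3S,4E)-hexa-1,4-dien-3-ol; 5 2-(bromomethyl)prop-2-enoic acid
Product: 6 (3S,4E)-hexa-1,4-dien-3-yl 2-(bromomethyl)prop-2-enoate
Conditions: DCC, DMAP (5 mol%), CH2Cl2, 0 °C
Reagents that add atoms: none
Why: Steglich esterification acylates oxygen only, so the carbinol configuration and the allylic bromide are retained.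

Step 4
Reactants: 6 (3S,4E)-hexa-1,4-dien-3-yl 2-(bromomethyl)prop-2-enoate
Product: 7 (5R)-3-(bromomethyl)-5-[(1E)-prop-1-en-1-yl]furan-2(5H)-one
Conditions: second-generation Hoveyda–Grubbs catalyst (5 mol%), CH2Cl2, 40 °C, 5 mM
Reagents that add atoms: none
Why: Ring-closing metathesis between the terminal vinyl group (which loads the catalyst much faster than the propenyl group) and the acrylate closes the butenolide with loss of ethene and leaves the propenyl group on C6.

Step 5
Reactants: 8 (2Z)-but-2-ene-1,4-diol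
Product: 9 (2Z)-1,4-bis{[tert-butyl(dimethyl)silyl]oxy}but-2-ene
Conditions: TBSCl (2.2 equiv), imidazole, DMF, rt
Reagents that add atoms: tert-butyl(chloro)dimethylsilane, CC(C)(C)[Si](C)(C)Cl
Why: Standard silylation of both primary alcohols.

Step 6
Reactants: 9 (2Z)-1,4-bis{[tert-butyl(dimethyl)silyl]oxy}but-2-ene
Product: 11 {[tert-butyl(dimethyl)silyl]oxy}acetaldehyde, via ozonide 10 (not isolated)
Conditions: O3, CH2Cl2, −78 °C; then PPh3, −78 °C to rt
Reagents that add atoms: ozone, [O-][O+]=O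
Why: Ozonolysis with reductive work-up cleaves the symmetrical alkene into two molecules of the C8–C9 aldehyde.

Step 7
Reactants: 7 (5R)-3-(bromomethyl)-5-[(1E)-prop-1-en-1-yl]furan-2(5H)-one; 11 {[tert-butyl(dimethyl)silyl]oxy}acetaldehyde
Product: 13 (4R,5R)-4-[(1R)-2-{[tert-butyl(dimethyl)silyl]oxy}-1-hydroxyethyl]-3-methylidene-5-[(1E)-prop-1-en-1-yl]oxolan-2-one, via allylchromium dichloride 12 (not isolated)
Conditions: CrCl2 (3 equiv), THF, 0 °C to rt; then H2O
Reagents that add atoms: none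
Why: Chromium Barbier (Nozaki–Hiyama) allylation reacts at the γ-carbon through a closed chair in which the ring holds C6 trans to the CH2Cr group (both C6 and the aldehyde substituent equatorial, giving the 7,8-relationship of the target), and the aldehyde adds to the face opposite the propenyl group (6,7-trans lactone).

Step 8
Reactants: 13 (4R,5R)-4-[(1R)-2-{[tert-butyl(dimethyl)silyl]oxy}-1-hydroxyethyl]-3-methylidene-5-[(1E)-prop-1-en-1-yl]oxolan-2-one; 14 (2S)-2-methylbutanoic acid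
Product: 15 (1R)-2-{[tert-butyl(dimethyl)silyl]oxy}-1-{(2R,3S)-4-methylidene-5-oxo-2-[(1E)-prop-1-en-1-yl]oxolan-3-yl}ethyl (2S)-2-methylbutanoate
Conditions: DCC, DMAP (10 mol%), CH2Cl2, 0 °C to rt
Reagents that add atoms: none
Why: Steglich esterification of the free 8-OH installs the side-chain ester with its (S) centre taken from the acid, and blocks translactonisation onto O8.

Step 9
Reactants: 15 (1R)-2-{[tert-butyl(dimethyl)silyl]oxy}-1-{(2R,3S)-4-methylidene-5-oxo-2-[(1E)-prop-1-en-1-yl]oxolan-3-yl}ethyl (2S)-2-methylbutanoate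
Product: 16 (1R)-2-hydroxy-1-{(2R,3S)-4-methylidene-5-oxo-2-[(1E)-prop-1-en-1-yl]oxolan-3-yl}ethyl (2S)-2-methylbutanoate
Conditions: HF·pyridine, THF, 0 °C
Reagents that add atoms: none
Why: Acidic fluoride desilylation frees the C9 alcohol without the base that would promote acyl migration or conjugate addition.

Step 10
Reactants: 16 (1R)-2-hydroxy-1-{(2R,3S)-4-methylidene-5-oxo-2-[(1E)-prop-1-en-1-yl]oxolan-3-yl}ethyl (2S)-2-methylbutanoate
Product: 17 (1R)-1-{(2R,3S)-4-methylidene-5-oxo-2-[(1E)-prop-1-en-1-yl]oxolan-3-yl}-2-oxoethyl (2S)-2-methylbutanoate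
Conditions: Dess–Martin periodinane, CH2Cl2, 0 °C to rt; used crude
Reagents that add atoms: none
Why: Dess–Martin oxidation gives the α-acyloxy aldehyde (fragment A) under near-neutral conditions that do not epimerise C8.

Step 11
Reactants: 18 but-3-en-1-ylmagnesium bromide; 19 prop-2-yn-1-ol
Product: 20 2-methylidenehex-5-en-1-ol
Conditions: 18 (2.5 equiv), CuI (10 mol%), THF/Et2O, −10 °C to rt; then H2O
Reagents that add atoms: none
Why: Copper-catalysed carbomagnesiation of propargyl alcohol (Duboudin–Jousseaume) delivers the butenyl group to the internal alkyne carbon under alkoxide direction, giving the 2-substituted allylic alcohol that carries C15, C4, C3, C2 and C1.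

Step 12
Reactants: 20 2-methylidenehex-5-en-1-ol
Product: 21 tert-butyl(dimethyl)[(2-methylidenehex-5-en-1-yl)oxy]silane
Conditions: TBSCl, imidazole, CH2Cl2, rt
Reagents that add atoms: tert-butyl(chloro)dimethylsilane, CC(C)(C)[Si](C)(C)Cl
Why: Silyl protection of the C15 alcohol.

Step 13
Reactants: 21 tert-butyl(dimethyl)[(2-methylidenehex-5-en-1-yl)oxy]silane; 1 (2E)-but-2-enal
Product: 22 (2E)-6-({[tert-butyl(dimethyl)silyl]oxy}methyl)hepta-2,6-dienal
Conditions: second-generation Grubbs catalyst (3 mol%), 1 (5 equiv), CH2Cl2, 40 °C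
Reagents that add atoms: none
Why: Cross-metathesis of the monosubstituted alkene with crotonaldehyde gives the (E)-enal (C14, C10, C1) while the 1,1-disubstituted alkene stays inert.

Step 14
Reactants: 22 (2E)-6-({[tert-butyl(dimethyl)silyl]oxy}methyl)hepta-2,6-dienal
Product: 23 (2Z)-6-({[tert-butyl(dimethyl)silyl]oxy}methyl)-2-iodohepta-2,6-dienal
Conditions: I2, pyridine/CH2Cl2, 0 °C to rt
Reagents that add atoms: iodine, II
Why: Johnson α-iodination (pyridine addition, iodination, elimination) gives the thermodynamic (Z)-α-iodoenal with iodine cis to the C2 chain, the geometry C9 will later take at C10.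

Step 15
Reactants: 23 (2Z)-6-({[tert-butyl(dimethyl)silyl]oxy}methyl)-2-iodohepta-2,6-dienal
Product: 24 tert-butyl{[(5Z)-6-iodo-7,7-dimethoxy-2-methylidenehept-5-en-1-yl]oxy}dimethylsilane
Conditions: MeOSiMe3, Me3SiOTf (5 mol%), CH2Cl2, −78 °C
Reagents that add atoms: methoxytrimethylsilane, CO[Si](C)(C)C
Why: Noyori aprotic acetalisation masks the C14 aldehyde without cleaving the silyl ether or moving the double bond (fragment B).

Step 16
Reactants: 17 (1R)-1-{(2R,3S)-4-methylidene-5-oxo-2-[(1E)-prop-1-en-1-yl]oxolan-3-yl}-2-oxoethyl (2S)-2-methylbutanoate; 24 tert-butyl{[(5Z)-6-iodo-7,7-dimethoxy-2-methylidenehept-5-en-1-yl]oxy}dimethylsilane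
Product: 26 (1R,2S,3E)-8-{[tert-butyl(dimethyl)silyl]oxy}-3-(dimethoxymethyl)-2-hydroxy-7-methylidene-1-{(2R,3S)-4-methylidene-5-oxo-2-[(1E)-prop-1-en-1-yl]oxolan-3-yl}oct-3-en-1-yl (2S)-2-methylbutanoate, via alkenylchromium dichloride 25 (not isolated)
Conditions: 24 (1.5 equiv), CrCl2 (6 equiv), NiCl2 (2 mol%), DMSO, rt; then H2O
Reagents that add atoms: none
Why: Nozaki–Hiyama–Kishi alkenylation keeps the iodide geometry (C9 cis to C2) and adds to the α-acyloxy aldehyde in the polar Felkin–Anh sense (nucleophile anti to the C8–O bond), giving the 8,9-anti (9S) alcohol with the ester already on O8.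

Step 17
Reactants: 26 (1R,2S,3E)-8-{[tert-butyl(dimethyl)silyl]oxy}-3-(dimethoxymethyl)-2-hydroxy-7-methylidene-1-{(2R,3S)-4-methylidene-5-oxo-2-[(1E)-prop-1-en-1-yl]oxolan-3-yl}oct-3-en-1-yl (2S)-2-methylbutanoate
Product: 27 (3aS,4R,5S,6E,10E,11aR)-10-({[tert-butyl(dimethyl)silyl]oxy}methyl)-6-(dimethoxymethyl)-5-hydroxy-3-methylidene-2-oxo-3a,4,5,8,9,11a-hexahydrocyclodeca[b]furan-4-yl (2S)-2-methylbutanoate
Conditions: second-generation Hoveyda–Grubbs catalyst (20 mol%), 1,4-benzoquinone (40 mol%), toluene, 80 °C, 1 mM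
Reagents that add atoms: none
Why: Ring-closing metathesis of the propenyl group onto the 1,1-disubstituted alkene closes the ten-membered 1,5-diene with loss of propene, and the ring-cis C4=C5 bond (E by CIP) is expected as the less strained geometry next to the cis C1=C10 bond.

Step 18
Reactants: 27 (3aS,4R,5S,6E,10E,11aR)-10-({[tert-butyl(dimethyl)silyl]oxy}methyl)-6-(dimethoxymethyl)-5-hydroxy-3-methylidene-2-oxo-3a,4,5,8,9,11a-hexahydrocyclodeca[b]furan-4-yl (2S)-2-methylbutanoate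
Product: 29 (3aS,4R,5S,6E,10E,11aR)-6-formyl-5-hydroxy-10-(hydroxymethyl)-3-methylidene-2-oxo-3a,4,5,8,9,11a-hexahydrocyclodeca[b]furan-4-yl (2S)-2-methylbutanoate, via silyl ether enal 28 (not isolated)
Conditions: 48% aq. HF, MeCN, 0 °C to rt
Reagents that add atoms: water, O
Why: Acid hydrolysis of the allylic acetal to the enal and fluoride cleavage of the primary silyl ether occur in one pot, and the acidic medium avoids base-promoted acyl shift from O8 to O9.

**Compound list**

1 | (2E)-but-2-enal | C/C=C/C=O | starting material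
2 | vinylmagnesium bromide | C=C[Mg]Br | starting material
3 | (±)-(4E)-hexa-1,4-dien-3-ol | C/C=C/C(O)C=C | intermediate
4 | (3S,4E)-hexa-1,4-dien-3-ol | C=C[C@H](O)/C=C/C | intermediate
5 | 2-(bromomethyl)prop-2-enoic acid | C=C(CBr)C(=O)O | starting material
6 | (3S,4E)-hexa-1,4-dien-3-yl 2-(bromomethyl)prop-2-enoate | C=C[C@H](OC(=O)C(=C)CBr)/C=C/C | intermediate
7 | (5R)-3-(bromomethyl)-5-[(1E)-prop-1-en-1-yl]furan-2(5H)-one | O=C1O[C@H](/C=C/C)C=C1CBr | intermediate
8 | (2Z)-but-2-ene-1,4-diol | OC/C=C\CO | starting material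
9 | (2Z)-1,4-bis{[tert-butyl(dimethyl)silyl]oxy}but-2-ene | CC(C)(C)[Si](C)(C)OC/C=C\CO[Si](C)(C)C(C)(C)C | intermediate
10 | 3,5-bis({[tert-butyl(dimethyl)silyl]oxy}methyl)-1,2,4-trioxolane (ozonide, cis/trans mixture) | CC(C)(C)[Si](C)(C)OCC1OOC(CO[Si](C)(C)C(C)(C)C)O1 | intermediate
11 | {[tert-butyl(dimethyl)silyl]oxy}acetaldehyde | CC(C)(C)[Si](C)(C)OCC=O | intermediate
12 | dichloro({(5R)-2-oxo-5-[(1E)-prop-1-en-1-yl]-2,5-dihydrofuran-3-yl}methyl)chromium (allylchromium dichloride, trivalent chromium) | O=C1O[C@H](/C=C/C)C=C1C[Cr](Cl)Cl | intermediate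
13 | (4R,5R)-4-[(1R)-2-{[tert-butyl(dimethyl)silyl]oxy}-1-hydroxyethyl]-3-methylidene-5-[(1E)-prop-1-en-1-yl]oxolan-2-one | C=C1C(=O)O[C@H](/C=C/C)[C@H]1[C@@H](O)CO[Si](C)(C)C(C)(C)C | intermediate
14 | (2S)-2-methylbutanoic acid | CC[C@H](C)C(=O)O | starting material
15 | (1R)-2-{[tert-butyl(dimethyl)silyl]oxy}-1-{(2R,3S)-4-methylidene-5-oxo-2-[(1E)-prop-1-en-1-yl]oxolan-3-yl}ethyl (2S)-2-methylbutanoate | C=C1C(=O)O[C@H](/C=C/C)[C@H]1[C@@H](OC(=O)[C@@H](C)CC)CO[Si](C)(C)C(C)(C)C | intermediate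
16 | (1R)-2-hydroxy-1-{(2R,3S)-4-methylidene-5-oxo-2-[(1E)-prop-1-en-1-yl]oxolan-3-yl}ethyl (2S)-2-methylbutanoate | C=C1C(=O)O[C@H](/C=C/C)[C@H]1[C@@H](OC(=O)[C@@H](C)CC)CO | intermediate
17 | (1R)-1-{(2R,3S)-4-methylidene-5-oxo-2-[(1E)-prop-1-en-1-yl]oxolan-3-yl}-2-oxoethyl (2S)-2-methylbutanoate | C=C1C(=O)O[C@H](/C=C/C)[C@H]1[C@@H](OC(=O)[C@@H](C)CC)C=O | intermediate
18 | but-3-en-1-ylmagnesium bromide | C=CCC[Mg]Br | starting material
19 | prop-2-yn-1-ol | C#CCO | starting material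
20 | 2-methylidenehex-5-en-1-ol | C=CCCC(=C)CO | intermediate
21 | tert-butyl(dimethyl)[(2-methylidenehex-5-en-1-yl)oxy]silane | C=CCCC(=C)CO[Si](C)(C)C(C)(C)C | intermediate
22 | (2E)-6-({[tert-butyl(dimethyl)silyl]oxy}methyl)hepta-2,6-dienal | O=C/C=C/CCC(=C)CO[Si](C)(C)C(C)(C)C | intermediate
23 | (2Z)-6-({[tert-butyl(dimethyl)silyl]oxy}methyl)-2-iodohepta-2,6-dienal | O=C/C(I)=C/CCC(=C)CO[Si](C)(C)C(C)(C)C | intermediate
24 | tert-butyl{[(5Z)-6-iodo-7,7-dimethoxy-2-methylidenehept-5-en-1-yl]oxy}dimethylsilane | COC(OC)/C(I)=C/CCC(=C)CO[Si](C)(C)C(C)(C)C | intermediate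
25 | [(2Z)-7-{[tert-butyl(dimethyl)silyl]oxy}-1,1-dimethoxy-6-methylidenehept-2-en-2-yl]dichlorochromium (alkenylchromium dichloride, trivalent chromium; Cr cis to the chain) | COC(OC)/C([Cr](Cl)Cl)=C/CCC(=C)CO[Si](C)(C)C(C)(C)C | intermediate
26 | (1R,2S,3E)-8-{[tert-butyl(dimethyl)silyl]oxy}-3-(dimethoxymethyl)-2-hydroxy-7-methylidene-1-{(2R,3S)-4-methylidene-5-oxo-2-[(1E)-prop-1-en-1-yl]oxolan-3-yl}oct-3-en-1-yl (2S)-2-methylbutanoate | C=C1C(=O)O[C@H](/C=C/C)[C@H]1[C@@H](OC(=O)[C@@H](C)CC)[C@@H](O)/C(C(OC)OC)=C\CCC(=C)CO[Si](C)(C)C(C)(C)C | intermediate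
27 | (3aS,4R,5S,6E,10E,11aR)-10-({[tert-butyl(dimethyl)silyl]oxy}methyl)-6-(dimethoxymethyl)-5-hydroxy-3-methylidene-2-oxo-3a,4,5,8,9,11a-hexahydrocyclodeca[b]furan-4-yl (2S)-2-methylbutanoate | C=C1C(=O)O[C@@H]2/C=C(/CO[Si](C)(C)C(C)(C)C)CC/C=C(/C(OC)OC)[C@H](O)[C@H](OC(=O)[C@@H](C)CC)[C@@H]12 | intermediate
28 | (3aS,4R,5S,6E,10E,11aR)-10-({[tert-butyl(dimethyl)silyl]oxy}methyl)-6-formyl-5-hydroxy-3-methylidene-2-oxo-3a,4,5,8,9,11a-hexahydrocyclodeca[b]furan-4-yl (2S)-2-methylbutanoate | C=C1C(=O)O[C@@H]2/C=C(/CO[Si](C)(C)C(C)(C)C)CC/C=C(/C=O)[C@H](O)[C@H](OC(=O)[C@@H](C)CC)[C@@H]12 | intermediate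
29 | (3aS,4R,5S,6E,10E,11aR)-6-formyl-5-hydroxy-10-(hydroxymethyl)-3-methylidene-2-oxo-3a,4,5,8,9,11a-hexahydrocyclodeca[b]furan-4-yl (2S)-2-methylbutanoate (CNP0331447.11) | C=C1C(=O)O[C@@H]2/C=C(/CO)CC/C=C(/C=O)[C@H](O)[C@H](OC(=O)[C@@H](C)CC)[C@@H]12 | target

**Step count**
- Total: 18 steps.
- Longest linear sequence: 11 steps (1–4, 7–10, 16–18).

**Three steps most likely to fail, with fallbacks**

Step 17 (ten-membered ring-closing metathesis onto a 1,1-disubstituted alkene; oligomerisation or wrong C4=C5 geometry). The fallback closes the ring at C9–C10 instead. It sets out from 16 and 24: cross-metathesis (second-generation Hoveyda–Grubbs catalyst, 24 in excess, CH2Cl2, 40 °C; the C4=C5 isomers are separated, and selectivity here is expected to be modest) gives the seco-alcohol F1. Dess–Martin oxidation gives the iodo-aldehyde F2. Intramolecular Nozaki–Hiyama–Kishi cyclisation (CrCl2, NiCl2 cat., DMSO, 2 mM) then forms C9–C10 and comes back to the route at 27.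

Step 16 (diastereoselectivity at C9 relies on Felkin–Anh control, and the α-acyloxy aldehyde is sensitive). The fallback replaces substrate control by reagent control. It sets out from 26 obtained as an unfavourable mixture at C9: Dess–Martin oxidation gives the enone F3, and reduction with (S)-2-methyl-CBS-oxazaborolidine (20 mol%) and catecholborane in toluene at −78 °C (alkenyl group assumed to act as the large substituent) comes back to 26.

Step 7 (the chromium Barbier must give the 7,8-relationship and avoid translactonisation of the chromium alkoxide onto O8). The fallback uses an isolable allylboron reagent. It sets out from 7: borylation with B2pin2 and Pd2(dba)3 (2.5 mol%) in toluene at 50 °C gives the allylboronate F4. Allylboration of 11 with Sc(OTf)3 (10 mol%) in toluene, −40 °C to rt, goes through the same closed chair and gives a neutral borate, and after aqueous work-up comes back to 13.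

**Further compounds**

F1 | step 17 | (1R)-1-{(2R,3S)-2-[(1E,5Z)-2-({[tert-butyl(dimethyl)silyl]oxy}methyl)-6-iodo-7,7-dimethoxyhepta-1,5-dien-1-yl]-4-methylidene-5-oxooxolan-3-yl}-2-hydroxyethyl (2S)-2-methylbutanoate | C=C1C(=O)O[C@H](/C=C(/CO[Si](C)(C)C(C)(C)C)CC/C=C(I)/C(OC)OC)[C@H]1[C@@H](OC(=O)[C@@H](C)CC)CO
F2 | step 17 | (1R)-1-{(2R,3S)-2-[(1E,5Z)-2-({[tert-butyl(dimethyl)silyl]oxy}methyl)-6-iodo-7,7-dimethoxyhepta-1,5-dien-1-yl]-4-methylidene-5-oxooxolan-3-yl}-2-oxoethyl (2S)-2-methylbutanoate | C=C1C(=O)O[C@H](/C=C(/CO[Si](C)(C)C(C)(C)C)CC/C=C(I)/C(OC)OC)[C@H]1[C@@H](OC(=O)[C@@H](C)CC)C=O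
F3 | step 16 | (1R,3Z)-8-{[tert-butyl(dimethyl)silyl]oxy}-3-(dimethoxymethyl)-7-methylidene-1-{(2R,3S)-4-methylidene-5-oxo-2-[(1E)-prop-1-en-1-yl]oxolan-3-yl}-2-oxooct-3-en-1-yl (2S)-2-methylbutanoate | C=C1C(=O)O[C@H](/C=C/C)[C@H]1[C@@H](OC(=O)[C@@H](C)CC)C(=O)/C(C(OC)OC)=C\CCC(=C)CO[Si](C)(C)C(C)(C)C
F4 | step 7 | (5R)-5-[(1E)-prop-1-en-1-yl]-3-[(4,4,5,5-tetramethyl-1,3,2-dioxaborolan-2-yl)methyl]furan-2(5H)-one | O=C1O[C@H](/C=C/C)C=C1CB2OC(C)(C)C(C)(C)O2
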